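**Retrosynthetic overview**
- Ring C is opened last (O1–C2, C2–C3 and C3–OH): the flavonol comes from chalcone 24 by Algar–Flynn–Oyamada oxidation, and 24 comes from ring A ketone 23 and ring B aldehyde 20 by Claisen–Schmidt condensation.
- The route rests on ring B: the prenyl-bearing carbons C2' and C3' and the oxygenated C4' are the β-carbon, α-carbon and carbonyl carbon of a 2,3-dialkylcyclohex-2-enone, so both vicinal prenyl groups are placed before the ring exists.
- That enone (11) is cut at C1'–C6' (Michael) and C2'=C3' (aldol) into keto ester 4 and vinyl ketone 8; dehydrogenation then gives the 4-hydroxybenzoate.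
- The C5' oxygen enters afterwards at the only free ortho position of the C4' phenol (ortho-formylation, Dakin oxidation); ring A is 2,4,6-trihydroxyacetophenone, C-prenylated once.
- Order of ring formation: ring B (step 4, aromatized in steps 5 to 7), ring A purchased, ring C last (step 16).

Key step: step 4

Remark: the target has no stereocentre; 9, 10, 11 and 25 are racemic (10 as a diastereomer mixture) and their stereocentres disappear later in the route.
Assumption: on bis-MOM protection of 22 the hydroxyl flanked by acetyl and prenyl (the more hindered one, held in the hydrogen bond to the carbonyl) stays free, so that ring C later closes next to the prenyl group (C8).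

Step 1
Reactants: 1 4-methylpent-3-enoic acid; 2 Meldrum's acid
Product: 4 ethyl 6-methyl-3-oxohept-5-enoate, via acyl Meldrum's acid 3 (not isolated)
Conditions: DCC, DMAP, CH2Cl2, 0 °C to rt; filter, acid wash; then EtOH, reflux
Reagents that add atoms: ethanol, CCO
Why: Carbodiimide C-acylation of Meldrum's acid followed by thermal loss of acetone and CO2 to an acylketene that ethanol traps (Oikawa–Yonemitsu β-keto ester synthesis) runs under neutral conditions that should leave the β,γ-alkene in place.

Step 2
Reactants: 5 6-methylhept-5-en-2-one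
Product: 6 1-(dimethylamino)-7-methyloct-6-en-3-one
Conditions: LiN(i-Pr)2 (LDA, commercial solution), THF, −78 °C; then Me2N=CH2 I (Eschenmoser's salt), −78 °C to rt
Reagents that add atoms: Eschenmoser's salt (N,N-dimethylmethylideneammonium iodide), C=[N+](C)C.[I-]
Why: Kinetic deprotonation gives the methyl-side lithium enolate, which the preformed iminium salt traps in a regiospecific Mannich reaction.

Step 3
Reactants: 6 1-(dimethylamino)-7-methyloct-6-en-3-one
Product: 8 7-methylocta-1,6-dien-3-one, via methiodide 7 (not isolated)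
Conditions: MeI, Et2O, rt; then NaHCO3 (aq), CH2Cl2, rt; BHT added, used at once
Reagents that add atoms: none
Why: Quaternisation turns the amine into a leaving group and mild base effects E1cB (Hofmann-type) elimination, the standard release of a vinyl ketone from a Mannich base.

Step 4
Reactants: 4 ethyl 6-methyl-3-oxohept-5-enoate; 8 7-methylocta-1,6-dien-3-one
Product: 11 racemic ethyl 2,3-bis(3-methylbut-2-en-1-yl)-4-oxocyclohex-2-ene-1-carboxylate, via Michael adduct 9 (not isolated), via ketol 10 (not isolated)
Conditions: pyrrolidine (0.3 equiv), AcOH (0.3 equiv), toluene, 0 °C to rt (8 added slowly to 4); then 80 °C, 4 Å MS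
Reagents that add atoms: none
Why: The doubly activated C2 methylene of 4 (as enol or pyrrolidine enamine) adds to the terminal carbon of 8 in a Michael reaction (bond C1'–C6'), after which the enamine of the new side-chain ketone attacks the keto ester ketone through its prenyl-bearing α-carbon and ketol 10 loses water to the tetrasubstituted enone (bond C2'=C3'). The closest known reaction type is the Hagemann ester synthesis, a Robinson annulation of a β-keto ester with an alkyl vinyl ketone under amine–acid catalysis. Ring B closes as a six-membered ring by a favoured 6-(enolendo)-exo-trig aldol. The one stereocentre that remains, the ester-bearing C1', forms without control and needs none because it becomes sp2 on aromatization, and the carbinol centres of 10 vanish on dehydration. The step needs the aldol to run from the vinyl-ketone methylene onto the keto ester ketone and not from the γ-methylene of the keto ester onto the side-chain ketone; this is secured because the amine forms its enamine at the unhindered dialkyl ketone, because the other enamine regioisomer of that ketone could only close a four-membered ring, and because the product is the conjugated tetrasubstituted enone, while the buffered, nearly neutral medium should keep both prenyl alkenes out of conjugation.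

Step 5
Reactants: 11 racemic ethyl 2,3-bis(3-methylbut-2-en-1-yl)-4-oxocyclohex-2-ene-1-carboxylate
Product: 12 ethyl 4-[(tert-butyldimethylsilyl)oxy]-2,3-bis(3-methylbut-2-en-1-yl)cyclohexa-1,3-diene-1-carboxylate
Conditions: TBSOTf, Et3N, CH2Cl2, 0 °C; Et3N-deactivated silica
Reagents that add atoms: tert-butyldimethylsilyl trifluoromethanesulfonate (TBSOTf), CC(C)(C)[Si](C)(C)OS(=O)(=O)C(F)(F)F
Why: Soft enolization of the silyl-activated enone removes the acidic ester α-hydrogen (γ to the ketone) to give the ester-conjugated silyl dienol ether, and any cross-conjugated isomer is an equally good cyclohexa-1,3-diene for the next step.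

Step 6
Reactants: 12 ethyl 4-[(tert-butyldimethylsilyl)oxy]-2,3-bis(3-methylbut-2-en-1-yl)cyclohexa-1,3-diene-1-carboxylate
Product: 13 ethyl 4-[(tert-butyldimethylsilyl)oxy]-2,3-bis(3-methylbut-2-en-1-yl)benzoate
Conditions: DDQ (1.0 equiv), 2,4,6-collidine, toluene, 0 °C to rt
Reagents that add atoms: none
Why: DDQ dehydrogenation of a cyclohexa-1,3-diene (hydride abstraction, then proton loss) is fast and driven by aromatization, so one equivalent should be used up before the prenyl methylenes react, and the silyl cap blocks oxidative chromene closure of the ortho-prenyl phenol.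

Step 7
Reactants: 13 ethyl 4-[(tert-butyldimethylsilyl)oxy]-2,3-bis(3-methylbut-2-en-1-yl)benzoate
Product: 14 ethyl 4-hydroxy-2,3-bis(3-methylbut-2-en-1-yl)benzoate
Conditions: TBAF, AcOH, THF, 0 °C
Reagents that add atoms: none
Why: Fluoride cleaves the aryl silyl ether, and the acetic acid buffer keeps the medium from becoming basic enough to touch the ester.

Step 8
Reactants: 14 ethyl 4-hydroxy-2,3-bis(3-methylbut-2-en-1-yl)benzoate
Product: 15 ethyl 5-formyl-4-hydroxy-2,3-bis(3-methylbut-2-en-1-yl)benzoate
Conditions: MgCl2, Et3N, (CH2O)n, THF, reflux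
Reagents that add atoms: paraformaldehyde (formaldehyde), C=O
Why: In the Casnati–Skattebøl ortho-formylation the magnesium phenoxide delivers formaldehyde only to an ortho carbon, and C5 is the single free one, so the second oxygen site is fixed without ambiguity.

Step 9
Reactants: 15 ethyl 5-formyl-4-hydroxy-2,3-bis(3-methylbut-2-en-1-yl)benzoate
Product: 17 ethyl 4,5-dihydroxy-2,3-bis(3-methylbut-2-en-1-yl)benzoate, via aryl formate 16 (not isolated)
Conditions: H2O2 (30% aq), NaOH (aq), THF, 0 °C to rt, N2; then NaH2PO4 (aq)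
Reagents that add atoms: hydrogen peroxide, OO
Why: In the Dakin oxidation hydroperoxide adds to the ortho-hydroxybenzaldehyde, aryl migration gives formate 16 and this is hydrolysed in the flask, while nucleophilic peroxide spares the prenyl alkenes and the para-phenoxide deactivates the ester toward hydroxide.

Step 10
Reactants: 17 ethyl 4,5-dihydroxy-2,3-bis(3-methylbut-2-en-1-yl)benzoate
Product: 18 ethyl 4,5-bis(methoxymethoxy)-2,3-bis(3-methylbut-2-en-1-yl)benzoate
Conditions: MOMCl, i-Pr2NEt, CH2Cl2, 0 °C to rt
Reagents that add atoms: chloromethyl methyl ether (MOMCl), COCCl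
Why: O-Alkylation of both catechol hydroxyls gives base-stable acetals that survive hydride, hydroxide and alkaline peroxide and can be removed at the end without hydrogenolysis.

Step 11
Reactants: 18 ethyl 4,5-bis(methoxymethoxy)-2,3-bis(3-methylbut-2-en-1-yl)benzoate
Product: 19 [4,5-bis(methoxymethoxy)-2,3-bis(3-methylbut-2-en-1-yl)phenyl]methanol
Conditions: LiAlH4, THF, 0 °C
Reagents that add atoms: none
Why: Hydride reduction of the ester to the benzylic alcohol leaves acetals and isolated alkenes untouched.

Step 12
Reactants: 19 [4,5-bis(methoxymethoxy)-2,3-bis(3-methylbut-2-en-1-yl)phenyl]methanol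
Product: 20 4,5-bis(methoxymethoxy)-2,3-bis(3-methylbut-2-en-1-yl)benzaldehyde
Conditions: MnO2, CH2Cl2, rt
Reagents that add atoms: none
Why: MnO2 oxidises benzylic alcohols selectively and stops at the aldehyde.

Step 13
Reactants: 21 2,4,6-trihydroxyacetophenone
Product: 22 1-[2,4,6-trihydroxy-3-(3-methylbut-2-en-1-yl)phenyl]ethan-1-one
Conditions: prenyl bromide (1.0 equiv), DBU, THF, rt; chromatography
Reagents that add atoms: prenyl bromide (1-bromo-3-methylbut-2-ene), CC(C)=CCBr
Why: The ambident phloroglucinol-type phenoxide is C-alkylated at one of its two equivalent nuclear positions, and the mono-C-prenyl ketone is separable from O-alkylated and dialkylated material.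

Step 14
Reactants: 22 1-[2,4,6-trihydroxy-3-(3-methylbut-2-en-1-yl)phenyl]ethan-1-one
Product: 23 1-[2-hydroxy-4,6-bis(methoxymethoxy)-3-(3-methylbut-2-en-1-yl)phenyl]ethan-1-one
Conditions: MOMCl (2.2 equiv), i-Pr2NEt, CH2Cl2, 0 °C
Reagents that add atoms: chloromethyl methyl ether (MOMCl), COCCl
Why: Selective O-alkylation takes the para hydroxyl and the less hindered ortho hydroxyl, while the hydroxyl between acetyl and prenyl stays chelated to the carbonyl and free.

Step 15
Reactants: 20 4,5-bis(methoxymethoxy)-2,3-bis(3-methylbut-2-en-1-yl)benzaldehyde; 23 1-[2-hydroxy-4,6-bis(methoxymethoxy)-3-(3-methylbut-2-en-1-yl)phenyl]ethan-1-one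
Product: 24 (E)-3-[4,5-bis(methoxymethoxy)-2,3-bis(3-methylbut-2-en-1-yl)phenyl]-1-[2-hydroxy-4,6-bis(methoxymethoxy)-3-(3-methylbut-2-en-1-yl)phenyl]prop-2-en-1-one
Conditions: KOH, EtOH–H2O, 0 °C to rt
Reagents that add atoms: none
Why: Claisen–Schmidt condensation of the methyl ketone with the non-enolisable aldehyde, followed by E1cB dehydration, gives the conjugated E-enone as the thermodynamic alkene.

Step 16
Reactants: 24 the chalcone of step 15
Product: 26 3-hydroxy-5,7-bis(methoxymethoxy)-2-[4,5-bis(methoxymethoxy)-2,3-bis(3-methylbut-2-en-1-yl)phenyl]-8-(3-methylbut-2-en-1-yl)-4H-chromen-4-one, via dihydroflavonol 25 (not isolated)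
Conditions: H2O2 (30% aq), NaOH (aq), MeOH–THF, 0 °C to rt
Reagents that add atoms: hydrogen peroxide, OO
Why: In the Algar–Flynn–Oyamada reaction alkaline peroxide oxidises the enone while the only free phenoxide (next to the prenyl group) closes ring C in the 6-endo sense to trans-dihydroflavonol 25, which is dehydrogenated in the same medium, with low temperature favouring flavonol over aurone and nucleophilic peroxide sparing the prenyl groups.

Step 17
Reactants: 26 the tetra-MOM flavonol of step 16
Product: 27 Broussoflavonol G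
Conditions: HCl (3 M aq)/MeOH 1:10, 40 °C, stopped at full conversion
Reagents that add atoms: none
Why: Acid-catalysed transacetalisation removes the four methoxymethyl groups as dimethoxymethane, and dilute acid at low temperature should limit cyclisation of the prenyl groups onto neighbouring phenols.

**Compound list**
1 | 4-methylpent-3-enoic acid | CC(C)=CCC(=O)O | starting material
2 | Meldrum's acid (2,2-dimethyl-1,3-dioxane-4,6-dione) | CC1(C)OC(=O)CC(=O)O1 | starting material
3 | 5-(1-hydroxy-4-methylpent-3-en-1-ylidene)-2,2-dimethyl-1,3-dioxane-4,6-dione | CC(C)=CCC(O)=C1C(=O)OC(C)(C)OC1=O | intermediate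
4 | ethyl 6-methyl-3-oxohept-5-enoate | CCOC(=O)CC(=O)CC=C(C)C | intermediate
5 | 6-methylhept-5-en-2-one | CC(=O)CCC=C(C)C | starting material
6 | 1-(dimethylamino)-7-methyloct-6-en-3-one | CN(C)CCC(=O)CCC=C(C)C | intermediate
7 | N,N,N,7-tetramethyl-3-oxooct-6-en-1-aminium iodide | C[N+](C)(C)CCC(=O)CCC=C(C)C.[I-] | intermediate
8 | 7-methylocta-1,6-dien-3-one | C=CC(=O)CCC=C(C)C | intermediate
9 | racemic ethyl 9-methyl-2-(4-methylpent-3-enoyl)-5-oxodec-8-enoate | CCOC(=O)C(CCC(=O)CCC=C(C)C)C(=O)CC=C(C)C | intermediate
10 | ethyl 2-hydroxy-2,3-bis(3-methylbut-2-en-1-yl)-4-oxocyclohexane-1-carboxylate (racemic, diastereomer mixture) | CCOC(=O)C1CCC(=O)C(CC=C(C)C)C1(O)CC=C(C)C | intermediate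
11 | racemic ethyl 2,3-bis(3-methylbut-2-en-1-yl)-4-oxocyclohex-2-ene-1-carboxylate | CCOC(=O)C1CCC(=O)C(CC=C(C)C)=C1CC=C(C)C | intermediate
12 | ethyl 4-[(tert-butyldimethylsilyl)oxy]-2,3-bis(3-methylbut-2-en-1-yl)cyclohexa-1,3-diene-1-carboxylate | CCOC(=O)C1=C(CC=C(C)C)C(CC=C(C)C)=C(O[Si](C)(C)C(C)(C)C)CC1 | intermediate
13 | ethyl 4-[(tert-butyldimethylsilyl)oxy]-2,3-bis(3-methylbut-2-en-1-yl)benzoate | CCOC(=O)c1ccc(O[Si](C)(C)C(C)(C)C)c(CC=C(C)C)c1CC=C(C)C | intermediate
14 | ethyl 4-hydroxy-2,3-bis(3-methylbut-2-en-1-yl)benzoate | CCOC(=O)c1ccc(O)c(CC=C(C)C)c1CC=C(C)C | intermediate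
15 | ethyl 5-formyl-4-hydroxy-2,3-bis(3-methylbut-2-en-1-yl)benzoate | CCOC(=O)c1cc(C=O)c(O)c(CC=C(C)C)c1CC=C(C)C | intermediate
16 | ethyl 5-(formyloxy)-4-hydroxy-2,3-bis(3-methylbut-2-en-1-yl)benzoate | CCOC(=O)c1cc(OC=O)c(O)c(CC=C(C)C)c1CC=C(C)C | intermediate
17 | ethyl 4,5-dihydroxy-2,3-bis(3-methylbut-2-en-1-yl)benzoate | CCOC(=O)c1cc(O)c(O)c(CC=C(C)C)c1CC=C(C)C | intermediate
18 | ethyl 4,5-bis(methoxymethoxy)-2,3-bis(3-methylbut-2-en-1-yl)benzoate | CCOC(=O)c1cc(OCOC)c(OCOC)c(CC=C(C)C)c1CC=C(C)C | intermediate
19 | [4,5-bis(methoxymethoxy)-2,3-bis(3-methylbut-2-en-1-yl)phenyl]methanol | OCc1cc(OCOC)c(OCOC)c(CC=C(C)C)c1CC=C(C)C | intermediate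
20 | 4,5-bis(methoxymethoxy)-2,3-bis(3-methylbut-2-en-1-yl)benzaldehyde | O=Cc1cc(OCOC)c(OCOC)c(CC=C(C)C)c1CC=C(C)C | intermediate
21 | 2,4,6-trihydroxyacetophenone | CC(=O)c1c(O)cc(O)cc1O | starting material
22 | 1-[2,4,6-trihydroxy-3-(3-methylbut-2-en-1-yl)phenyl]ethan-1-one | CC(=O)c1c(O)cc(O)c(CC=C(C)C)c1O | intermediate
23 | 1-[2-hydroxy-4,6-bis(methoxymethoxy)-3-(3-methylbut-2-en-1-yl)phenyl]ethan-1-one | CC(=O)c1c(OCOC)cc(OCOC)c(CC=C(C)C)c1O | intermediate
24 | (E)-3-[4,5-bis(methoxymethoxy)-2,3-bis(3-methylbut-2-en-1-yl)phenyl]-1-[2-hydroxy-4,6-bis(methoxymethoxy)-3-(3-methylbut-2-en-1-yl)phenyl]prop-2-en-1-one | O=C(/C=C/c1cc(OCOC)c(OCOC)c(CC=C(C)C)c1CC=C(C)C)c1c(OCOC)cc(OCOC)c(CC=C(C)C)c1O | intermediate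
25 | racemic trans-3-hydroxy-5,7-bis(methoxymethoxy)-2-[4,5-bis(methoxymethoxy)-2,3-bis(3-methylbut-2-en-1-yl)phenyl]-8-(3-methylbut-2-en-1-yl)chroman-4-one (one enantiomer drawn) | O=C1c2c(OCOC)cc(OCOC)c(CC=C(C)C)c2O[C@H](c2cc(OCOC)c(OCOC)c(CC=C(C)C)c2CC=C(C)C)[C@H]1O | intermediate
26 | 3-hydroxy-5,7-bis(methoxymethoxy)-2-[4,5-bis(methoxymethoxy)-2,3-bis(3-methylbut-2-en-1-yl)phenyl]-8-(3-methylbut-2-en-1-yl)-4H-chromen-4-one | O=c1c(O)c(-c2cc(OCOC)c(OCOC)c(CC=C(C)C)c2CC=C(C)C)oc2c(CC=C(C)C)c(OCOC)cc(OCOC)c12 | intermediate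
27 | Broussoflavonol G, 2-[4,5-dihydroxy-2,3-bis(3-methylbut-2-en-1-yl)phenyl]-3,5,7-trihydroxy-8-(3-methylbut-2-en-1-yl)-4H-chromen-4-one | CC(C)=CCc1c(-c2oc3c(CC=C(C)C)c(O)cc(O)c3c(=O)c2O)cc(O)c(O)c1CC=C(C)C | target

**Step count**
Total: 17 steps. Longest linear sequence: 14 steps (from 5 through steps 2 to 12 and 15 to 17). Step 1 and steps 13 and 14 are the convergent branches.

**Steps most likely to fail**

Step 4. Polymerisation of the vinyl ketone may outrun conjugate addition, and the aldol may run in the wrong direction or a prenyl double bond may migrate into conjugation during the heated condensation. The fallback sets out from 4 and comes back at 11. Keto ester 4 is annulated with methyl vinyl ketone under the same pyrrolidine–AcOH catalysis, the parent Hagemann case in which the aldol donor is a methyl group, to give racemic ethyl 2-(3-methylbut-2-en-1-yl)-4-oxocyclohex-2-ene-1-carboxylate F1. Its extended enolate (KOt-Bu, t-BuOH–THF) is then alkylated at C3 with prenyl bromide, the classical C3 alkylation of Hagemann's ester, which gives 11.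

Step 6. Hydride abstraction at a prenyl methylene, or early loss of the silyl group followed by oxidative chromene closure, may compete with ring dehydrogenation. The fallback sets out from 11 and comes back at 14, so steps 5 to 7 are bypassed. The lithium dienolate of 11 (LiN(SiMe3)2, THF, −78 °C) is brominated with 1,2-dibromotetrachloroethane, a bromine donor inert to alkenes, to give racemic ethyl 1-bromo-2,3-bis(3-methylbut-2-en-1-yl)-4-oxocyclohex-2-ene-1-carboxylate F2. DBU at rt then removes HBr and the dienone tautomerises to phenol 14; a regioisomeric bromide would lose HBr to the same phenol.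

Step 16. The phenoxide may close in the 5-exo sense onto the α-carbon (aurone pathway), which the 6'-alkoxy group and the ortho-substituted ring B can favour, or the oxidation may stall. The fallback sets out from 24 and comes back at 26; it forms the C3–O bond only after the six-membered ring exists. Chalcone 24 is isomerised by 6-endo oxa-Michael closure (NaOAc, EtOH, reflux) to racemic 5,7-bis(methoxymethoxy)-2-[4,5-bis(methoxymethoxy)-2,3-bis(3-methylbut-2-en-1-yl)phenyl]-8-(3-methylbut-2-en-1-yl)chroman-4-one F3. Its lithium enolate (LiN(SiMe3)2, THF, −78 °C) is hydroxylated with 2-(phenylsulfonyl)-3-phenyloxaziridine to give 25, now isolated, and 25 is dehydrogenated to 26 in the NaOH/H2O2 medium of step 16.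

**Further compounds**
F1 | step 4 | racemic ethyl 2-(3-methylbut-2-en-1-yl)-4-oxocyclohex-2-ene-1-carboxylate | CCOC(=O)C1CCC(=O)C=C1CC=C(C)C
F2 | step 6 | racemic ethyl 1-bromo-2,3-bis(3-methylbut-2-en-1-yl)-4-oxocyclohex-2-ene-1-carboxylate | CCOC(=O)C1(Br)CCC(=O)C(CC=C(C)C)=C1CC=C(C)C
F3 | step 16 | racemic 5,7-bis(methoxymethoxy)-2-[4,5-bis(methoxymethoxy)-2,3-bis(3-methylbut-2-en-1-yl)phenyl]-8-(3-methylbut-2-en-1-yl)chroman-4-one | O=C1CC(c2cc(OCOC)c(OCOC)c(CC=C(C)C)c2CC=C(C)C)Oc2c(CC=C(C)C)c(OCOC)cc(OCOC)c12
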